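## The problem

Compound 18 is a 3,3''-biflavanone: two 2-(4-methoxyphenyl)chroman-4-one units joined by one C3–C3'' single bond between two separate pyranone rings. Unprimed locants denote the half whose ring A carries hydroxyls at C5 and C7; doubly primed locants denote the half with a hydroxyl at C5'' and a methyl ether at C7''. Because the two A rings differ, the halves must be told apart by construction; treating them as identical ends in a statistical problem. The four contiguous stereocentres C2, C3, C3'' and C2'' are all R, which places the 2-aryl group and the C3 substituent cis on each ring, the less stable arrangement of a 3-substituted flavanone. C3 and C3'' are α to ketones, and C2 and C2'' are benzylic ether carbons β to them, so base or acid epimerises C3 to the trans series or opens the O1–C2 bond. The cis relationship must therefore be set under kinetic control, the ketones must appear late, and the three phenols must be released under neutral conditions. Stereocontrol can be relayed: a 2-aryl group on a 2H-chromene shields one face of C3=C4, so C2 can set C3 and C2'' can set C3'', and the relationship between the halves follows once C2 and C2'' are fixed in the absolute sense. The enabling feature is that C3 and C3'' are directly bonded ring carbons of two pyran rings, each flanked by a C4 on an arene and a C2 on the ring oxygen. This is the pattern left when an alkyne C3≡C3'', whose two propargylic carbons bear ortho-vinylaryl ethers, closes twice by metathesis.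

## Retrosynthesis

**18 back to 16.** No skeletal bond is cut. The three phenols of 18 are masked as benzyl ethers in diketone 17, so the last step is a neutral hydrogenolysis. The two ketones of 17 are taken back to the secondary benzylic alcohols of diol 16. Keeping C4 and C4'' at the alcohol level until the penultimate step means C3 and C3'' are not enolisable during the steps before it. The forward oxidation must be non-basic and non-acidic.

**16 back to 14.** The C3–H, C4–O, C3''–H and C4''–O bonds are removed, giving the 3,3''-bi(2H-chromene) 14. Hydroboration–oxidation is preferred to the neighbouring options because it installs hydrogen at C3 and oxygen at C4 in one syn addition. Hydrogenation followed by benzylic oxidation is held in reserve as a fallback, and epoxidation cannot deliver the C3 hydrogen. Boron should go to the less substituted, benzylic terminus of each trisubstituted alkene (bis-adduct 15). Addition anti to the pseudo-axial 2-aryl group places the new C3 hydrogen cis to H2, which is the cis-flavanone arrangement. Four stereocentres disappear; 14 retains only C2 and C2''.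

**14 back to 13 (key disconnection).** The C3=C4 and C3''=C4'' double bonds are cut, giving the acyclic dienyne 13, in which the alkyne is the future C3–C3'' bond and the two styrene units are the future C4 and C4''. Cutting C3–C3'' instead would require joining two hindered vinyl partners and building each ring separately. Cutting O1–C2 would reopen the stereocentres. Both pyran rings are removed at once, and 13 is assembled from two nearly identical halves around an alkyne. The forward step must start at a styrene, close two six-membered rings, and leave the propargylic ether centres untouched.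

**13 back to 11 and 4.** The second styrene of 13 is taken back to the aldehyde of 12 (methylenation), and the O1''–C2'' ether bond of 12 is cut to propargylic alcohol 11 and salicylaldehyde 4. The aldehyde form of the phenol is chosen for the etherification because the chelated hydroxyl is more acidic and the ring less C-nucleophilic than in an electron-rich vinylphenol. The forward Mitsunobu reaction must invert a 4-methoxybenzylic, propargylic carbinol cleanly.

**11 back to 10 and 5.** The C2''–C3'' bond is cut, giving terminal alkyne 10 and 4-methoxybenzaldehyde 5. Introducing the two aldehyde units one after the other avoids forming both carbinols at once, which would then need a statistical mono-etherification. A catalyst-controlled alkynylation sets the R carbinol, which the Mitsunobu step inverts to the S ether.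

**10 back to 7 and 2; 7 back to 5 and 6.** Alkyne 10 comes from aldehyde 8 by methylenation and desilylation in one flask (via 9). Ether 8 is cut at O1–C2 to carbinol 7 and salicylaldehyde 2. Carbinol 7 is cut at C2–C3 to 5 and ethynyltrimethylsilane 6; the silyl group blocks the alkyne terminus during the first etherification.

**2 and 4 back to 1.** Both phenol partners come from 2,4,6-trihydroxybenzaldehyde 1 by O-alkylations whose order is dictated by the two chelated ortho-hydroxyls: double benzylation gives 2; methylation at the para oxygen gives 3 and one benzylation then gives 4. The 7''-methyl ether is thus in place before the halves are joined.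

## Roads not taken

**Alternative 1:** The cut is C3–C3'' together with both benzylic C2–O bonds, leading back to a tethered bis(4-hydroxycinnamate) such as the threo-butane-2,3-diyl diester A1, of the enantiomeric series that gives A2. In the forward direction a one-electron oxidant (a ferric salt, or a laccase under oxygen) joins the two β-carbons, each ester carbonyl oxygen closes on the opposite benzylic carbon, and hydrolysis releases the tether to leave dilactone A2.
- Merits: one operation makes the central bond and four contiguous stereocentres in a rigid cis-fused bicycle, without protecting groups and from very cheap material.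
- Weak points: in A2 the oxygens on C2 and C2'' are lactone oxygens, not ring-A phenol oxygens, and both A rings are absent. To reach 18, each carbonyl carbon must be C-acylated onto an arene and each benzylic C–O bond must be broken and remade as an aryl ether. That passes through a quinone methide or benzylic cation, so the C2 configuration is lost and reclosure favours the trans-flavanone. Two different A rings would have to be attached to a twofold-symmetric compound.
- Comparison: as a route to the C3–C3'' bond with its stereocentres, A2 is reached in fewer steps than 14, and its key step creates stereocentres where the metathesis creates none. Against this, 13 already contains both O1–C2 bonds, both distinct A rings and both C2 configurations, and none of them is broken afterwards. The price is three further steps to add C3–H and C4=O.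

**Alternative 2:** The cut is C2–C3 of the first half, leading back to α-diazo ketone A3. A chiral dirhodium tetraprolinate releases nitrogen and the carbenoid inserts into the benzylic C–H bond of the 4-methoxybenzyl ether, closing the pyranone with C2 and C3 cis to give A4.
- Merits: the route is convergent, the cis relationship comes from a concerted insertion, and both C4 carbons are already ketones, so no boron chemistry or oxidation is needed.
- Weak points: the carbenoid sits between an aryl ketone and a chromone, not the aryl diazoacetate type for which such catalysts are most selective. The ring A of A3 carries a second ortho benzylic ether (the 5-O-benzyl group) whose C–H bonds are equally placed for six-membered insertion. A4 is still a flavone in its second half: C2''=C3'' must take up two hydrogens cis on the correct face of a tetrasubstituted, electron-rich double bond, while C3, now α to a ketone and attached to the chromone, must not epimerise.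
- Comparison: on oxidation level at C4, A4 is better placed than 14. The chosen plan sets against this that C2 and C2'' are fixed independently by the same catalyst-controlled reaction and both halves are finished by one common operation, whereas this road needs two unrelated stereochemical solutions.

**Alternative 3:** The cuts are O1–C2, C3–C4, O1''–C2'' and C3''–C4'', leading back to 2,5-bis(4-methoxyphenyl)furan A5 and salicyl alcohol A6. A chiral phosphoric acid dehydrates A6 to the ortho-quinone methide A7, two molecules of which add [4+2] to the two furan double bonds to give the furan-bridged bis-ketal A8.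
- Merits: this is the most convergent of the four plans. Four bonds, both pyran rings and all four stereocentres come from two simple pieces, and cis ring fusion is guaranteed by the cycloaddition.
- Weak points: the first addition must dearomatise a diaryl-conjugated furan and competes with simple C-alkylation and rearomatisation. In A8, C2 and C2'' are ketal carbons and C4 and C4'' are methylenes, so both C2–H bonds must be made by reductive ketal opening through a 2-aryl oxocarbenium ion, with the configuration at C2 decided only then, and both C4 must be oxidised in the presence of newly benzylic C2–H bonds. As formulated, A8 carries four benzyl ethers, so the O7'' methyl ether is not distinguished.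
- Comparison: per step, this road forms more bonds and stereocentres than the metathesis, which forms two bonds and no stereocentre. The chosen plan sets against this that C2 and C2'' are set before the key step and never pass through a cation, that C4 is oxygenated by alkene functionalisation and not C–H oxidation, and that the two A rings are distinguished from the start.

Key step: step 10

Assumption: the (S,S) antipode of the ProPhenol ligand is written for alkynyl transfer to the Si face of 4-methoxybenzaldehyde (R carbinols 7 and 11); if the facial sense is the opposite, the (R,R) ligand is used and nothing else changes.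

## Route

Step 1
Reactants: 1 2,4,6-trihydroxybenzaldehyde
Product: 2 2,4-bis(benzyloxy)-6-hydroxybenzaldehyde
Conditions: BnBr (2.1 equiv), K2CO3 (2.2 equiv), DMF, 0 °C → rt
Reagents that add atoms: benzyl bromide, BrCc1ccccc1
Why: Williamson etherification; the para hydroxyl reacts first and one chelated ortho hydroxyl second, while the last one stays locked in the hydrogen bond to the formyl group, so alkylation should stop at the dibenzyl ether.

Step 2
Reactants: 1 2,4,6-trihydroxybenzaldehyde
Product: 3 2,6-dihydroxy-4-methoxybenzaldehyde
Conditions: MeI (1.0 equiv), CsHCO3 (1.1 equiv), MeCN, 50 °C (sealed)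
Reagents that add atoms: iodomethane, CI
Why: Regioselective Williamson methylation; the weak hydrogencarbonate base ionises only the vinylogous-acid 4-hydroxyl, and the two ortho hydroxyls remain chelated to the aldehyde.

Step 3
Reactants: 3 2,6-dihydroxy-4-methoxybenzaldehyde
Product: 4 2-(benzyloxy)-6-hydroxy-4-methoxybenzaldehyde
Conditions: BnBr (1.0 equiv), K2CO3 (1.05 equiv), DMF, rt
Reagents that add atoms: benzyl bromide, BrCc1ccccc1
Why: Williamson etherification of one of two equivalent chelated hydroxyls; after the first benzylation the remaining hydroxyl is the only hydrogen-bond donor to the carbonyl and reacts much more slowly, as in step 1.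

Step 4
Reactants: 5 4-methoxybenzaldehyde; 6 ethynyltrimethylsilane
Product: 7 (1R)-1-(4-methoxyphenyl)-3-(trimethylsilyl)prop-2-yn-1-ol
Conditions: 6 (3 equiv), Me2Zn (3 equiv), (S,S)-ProPhenol (20 mol%), Ph3P=O (40 mol%), toluene, 0 → 4 °C; aq. NH4Cl
Reagents that add atoms: none
Why: Zinc–ProPhenol catalysed enantioselective alkynylation of an aromatic aldehyde; the dinuclear zinc complex binds aldehyde and alkynylzinc together and delivers the alkynyl group to the Si face, setting the R carbinol under catalyst control.

Step 5
Reactants: 7 (1R)-1-(4-methoxyphenyl)-3-(trimethylsilyl)prop-2-yn-1-ol; 2 2,4-bis(benzyloxy)-6-hydroxybenzaldehyde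
Product: 8 2,4-bis(benzyloxy)-6-{[(1S)-1-(4-methoxyphenyl)-3-(trimethylsilyl)prop-2-yn-1-yl]oxy}benzaldehyde
Conditions: PPh3 (1.3 equiv), DIAD (1.3 equiv), toluene, −20 → 0 °C
Reagents that add atoms: none
Why: Mitsunobu etherification with inversion (R carbinol to S ether); the chelated salicylaldehyde is acidic enough to protonate the betaine, the non-polar solvent and low temperature disfavour ionisation of the alkoxyphosphonium ion, and the silyl group blocks attack at the remote alkyne carbon.

Step 6
Reactants: 8 2,4-bis(benzyloxy)-6-{[(1S)-1-(4-methoxyphenyl)-3-(trimethylsilyl)prop-2-yn-1-yl]oxy}benzaldehyde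
Product: 10 1,5-bis(benzyloxy)-2-ethenyl-3-{[(1R)-1-(4-methoxyphenyl)prop-2-yn-1-yl]oxy}benzene, via silylated styrene 9 (not isolated)
Conditions: Ph3PCH3Br (1.5 equiv), KOtBu (1.4 equiv), THF, 0 °C → rt; then MeOH, K2CO3 (0.2 equiv), rt
Reagents that add atoms: methyltriphenylphosphonium bromide, C[P+](c1ccccc1)(c1ccccc1)c1ccccc1.[Br-]
Why: Wittig methylenation of the hindered but non-enolisable aldehyde, followed in the same flask by methanolysis of the alkynyl C–Si bond. The stereocentre is not touched; its descriptor changes from S (9) to R (10) only because ethynyl ranks below aryl whereas silylethynyl ranks above it.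

Step 7
Reactants: 10 1,5-bis(benzyloxy)-2-ethenyl-3-{[(1R)-1-(4-methoxyphenyl)prop-2-yn-1-yl]oxy}benzene; 5 4-methoxybenzaldehyde
Product: 11 (1R,4S)-4-[3,5-bis(benzyloxy)-2-ethenylphenoxy]-1,4-bis(4-methoxyphenyl)but-2-yn-1-ol
Conditions: 5 (1.5 equiv), Me2Zn (2.5 equiv), (S,S)-ProPhenol (20 mol%), Ph3P=O (40 mol%), toluene, 0 → 4 °C; aq. NH4Cl
Reagents that add atoms: none
Why: The same zinc–ProPhenol alkynylation as in step 4; the existing ether centre is four atoms away across a linear alkyne, so the new R carbinol should be set by the catalyst alone (Si-face addition), and mild alkyne metalation by Me2Zn spares the propargylic ether.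

Step 8
Reactants: 11 (1R,4S)-4-[3,5-bis(benzyloxy)-2-ethenylphenoxy]-1,4-bis(4-methoxyphenyl)but-2-yn-1-ol; 4 2-(benzyloxy)-6-hydroxy-4-methoxybenzaldehyde
Product: 12 2-(benzyloxy)-6-{[(1S,4S)-4-[3,5-bis(benzyloxy)-2-ethenylphenoxy]-1,4-bis(4-methoxyphenyl)but-2-yn-1-yl]oxy}-4-methoxybenzaldehyde
Conditions: PPh3 (1.3 equiv), DIAD (1.3 equiv), toluene, −20 → 0 °C
Reagents that add atoms: none
Why: Second Mitsunobu etherification with inversion (R carbinol to S ether), on the same type of carbinol and with the same type of chelated phenol as step 5; 11 has a single hydroxyl and 4 a single phenol, so no selectivity question arises.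

Step 9
Reactants: 12 2-(benzyloxy)-6-{[(1S,4S)-4-[3,5-bis(benzyloxy)-2-ethenylphenoxy]-1,4-bis(4-methoxyphenyl)but-2-yn-1-yl]oxy}-4-methoxybenzaldehyde
Product: 13 (1S,4S)-1-[3-(benzyloxy)-2-ethenyl-5-methoxyphenoxy]-4-[3,5-bis(benzyloxy)-2-ethenylphenoxy]-1,4-bis(4-methoxyphenyl)but-2-yne
Conditions: Ph3PCH3Br (1.5 equiv), KOtBu (1.4 equiv), THF, 0 °C → rt
Reagents that add atoms: methyltriphenylphosphonium bromide, C[P+](c1ccccc1)(c1ccccc1)c1ccccc1.[Br-]
Why: Wittig methylenation as in step 6; the ylide is kept in slight excess over base so that no free alkoxide meets the propargylic C–H bonds.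

Step 10
Reactants: 13 (1S,4S)-1-[3-(benzyloxy)-2-ethenyl-5-methoxyphenoxy]-4-[3,5-bis(benzyloxy)-2-ethenylphenoxy]-1,4-bis(4-methoxyphenyl)but-2-yne
Product: 14 (2S,2''S)-5,5'',7-tris(benzyloxy)-7''-methoxy-2,2''-bis(4-methoxyphenyl)-2H,2''H-3,3''-bichromene
Conditions: RuCl2(=CHPh)(H2IMes)(PCy3) (second-generation Grubbs catalyst, 10 mol%), toluene (0.005 M), 60 °C, argon stream, dark
Reagents that add atoms: none
Why: After phosphine loss the ruthenium carbene exchanges onto one terminal styrene of 13 (ene-first initiation, since the internal alkyne is shielded by two branched propargylic carbons), giving an aryl-substituted carbene at C4 or C4''. This carbene adds across the tethered alkyne through a ruthenacyclobutene in the exo mode, bonding to the nearer alkyne carbon, so the first six-membered 2H-chromene forms and the metal moves to the other alkyne carbon as a vinylcarbene; the endo mode would give a strained seven-membered ring. The vinylcarbene lies one six-membered ring away from the second styrene and closes the second chromene by ordinary ring-closing alkene metathesis, releasing Ru=CH2 and, overall, one ethene. The closest known reaction type is tandem dienyne ring-closing metathesis of a central alkyne flanked by two tethered alkenes to give two rings joined through a 1,3-diene, together with enyne metathesis of 2-vinylphenyl propargyl ethers to 3-vinyl-2H-chromenes. No stereocentre is created: C2 and C2'' are spectators whose bonds the carbene chemistry does not touch, so the arrangement of 13 is carried into 14 (still S,S). Because the halves differ only in a remote ether group, initiation at either styrene leads to the same diene. The step needs double six-membered closure to win over dimerising cross-metathesis and over methylene capping of the vinylcarbene; high dilution, removal of ethene in the argon stream and the favourable ring size should secure it. The neutral medium and exclusion of light protect the acid- and light-sensitive 2-aryl-2H-chromene rings.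

Step 11
Reactants: 14 (2S,2''S)-5,5'',7-tris(benzyloxy)-7''-methoxy-2,2''-bis(4-methoxyphenyl)-2H,2''H-3,3''-bichromene
Product: 16 (2R,3S,4S,2''R,3''S,4''S)-5,5'',7-tris(benzyloxy)-7''-methoxy-2,2''-bis(4-methoxyphenyl)-3,3''-bichromane-4,4''-diol, via bis(alkylborane) 15 (not isolated)
Conditions: BH3·THF (6 equiv), THF, 0 °C → rt; then 3 M NaOH, 30% H2O2, 0 °C → rt
Reagents that add atoms: hydrogen peroxide, OO; borane–tetrahydrofuran, B.C1CCOC1 (its boron is carried only in 15)
Why: Hydroboration–oxidation; boron should go to C4 and C4'', the less substituted benzylic termini of the 2,3-disubstituted diene, as in hydroboration of 3-substituted 2H-chromenes to chroman-4-ols. Syn addition occurs on the face opposite the pseudo-axial 2-aryl group of each ring, so each new C3 hydrogen is cis to H2 (C2 controls C3, C2'' controls C3''), and oxidation with retention gives the 3,4-trans alcohols.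

Step 12
Reactants: 16 (2R,3S,4S,2''R,3''S,4''S)-5,5'',7-tris(benzyloxy)-7''-methoxy-2,2''-bis(4-methoxyphenyl)-3,3''-bichromane-4,4''-diol
Product: 17 (2R,3R,2''R,3''R)-5,5'',7-tris(benzyloxy)-7''-methoxy-2,2''-bis(4-methoxyphenyl)-3,3''-bichromane-4,4''-dione
Conditions: Dess–Martin periodinane (3 equiv), NaHCO3, CH2Cl2, 0 °C → rt
Reagents that add atoms: none
Why: Dess–Martin oxidation of two secondary benzylic alcohols under buffered, near-neutral conditions, which should leave the epimerisable cis C3 and C3'' centres and the O1–C2 bonds intact (the descriptors at C3 and C3'' change from S to R only through the new priority of C4).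

Step 13
Reactants: 17 (2R,3R,2''R,3''R)-5,5'',7-tris(benzyloxy)-7''-methoxy-2,2''-bis(4-methoxyphenyl)-3,3''-bichromane-4,4''-dione
Product: 18 (2R,3R,2''R,3''R)-5,5'',7-trihydroxy-7''-methoxy-2,2''-bis(4-methoxyphenyl)-3,3''-bichromane-4,4''-dione
Conditions: H2 (1 atm), 10% Pd/C, EtOAc, rt
Reagents that add atoms: none
Why: Hydrogenolysis of three aryl benzyl ethers under neutral conditions, the standard way to release flavanone phenols; the electron-rich aryl ketones and the cyclic C2–O1 ethers are expected to survive at ambient pressure, and no acid or base reaches the cis stereocentres.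

## Compound list

1 | 2,4,6-trihydroxybenzaldehyde | O=Cc1c(O)cc(O)cc1O | starting material
2 | 2,4-bis(benzyloxy)-6-hydroxybenzaldehyde | O=Cc1c(O)cc(OCc2ccccc2)cc1OCc1ccccc1 | intermediate
3 | 2,6-dihydroxy-4-methoxybenzaldehyde | COc1cc(O)c(C=O)c(O)c1 | intermediate
4 | 2-(benzyloxy)-6-hydroxy-4-methoxybenzaldehyde | COc1cc(O)c(C=O)c(OCc2ccccc2)c1 | intermediate
5 | 4-methoxybenzaldehyde | COc1ccc(C=O)cc1 | starting material
6 | ethynyltrimethylsilane | C#C[Si](C)(C)C | starting material
7 | (1R)-1-(4-methoxyphenyl)-3-(trimethylsilyl)prop-2-yn-1-ol | COc1ccc([C@@H](O)C#C[Si](C)(C)C)cc1 | intermediate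
8 | 2,4-bis(benzyloxy)-6-{[(1S)-1-(4-methoxyphenyl)-3-(trimethylsilyl)prop-2-yn-1-yl]oxy}benzaldehyde | COc1ccc([C@H](Oc2cc(OCc3ccccc3)cc(OCc3ccccc3)c2C=O)C#C[Si](C)(C)C)cc1 | intermediate
9 | {(3S)-3-[3,5-bis(benzyloxy)-2-ethenylphenoxy]-3-(4-methoxyphenyl)prop-1-yn-1-yl}trimethylsilane | COc1ccc([C@H](Oc2cc(OCc3ccccc3)cc(OCc3ccccc3)c2C=C)C#C[Si](C)(C)C)cc1 | intermediate (not isolated)
10 | 1,5-bis(benzyloxy)-2-ethenyl-3-{[(1R)-1-(4-methoxyphenyl)prop-2-yn-1-yl]oxy}benzene | COc1ccc([C@H](Oc2cc(OCc3ccccc3)cc(OCc3ccccc3)c2C=C)C#C)cc1 | intermediate
11 | (1R,4S)-4-[3,5-bis(benzyloxy)-2-ethenylphenoxy]-1,4-bis(4-methoxyphenyl)but-2-yn-1-ol | COc1ccc([C@H](Oc2cc(OCc3ccccc3)cc(OCc3ccccc3)c2C=C)C#C[C@H](O)c2ccc(OC)cc2)cc1 | intermediate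
12 | 2-(benzyloxy)-6-{[(1S,4S)-4-[3,5-bis(benzyloxy)-2-ethenylphenoxy]-1,4-bis(4-methoxyphenyl)but-2-yn-1-yl]oxy}-4-methoxybenzaldehyde | COc1ccc([C@H](Oc2cc(OCc3ccccc3)cc(OCc3ccccc3)c2C=C)C#C[C@@H](Oc2cc(OC)cc(OCc3ccccc3)c2C=O)c2ccc(OC)cc2)cc1 | intermediate
13 | (1S,4S)-1-[3-(benzyloxy)-2-ethenyl-5-methoxyphenoxy]-4-[3,5-bis(benzyloxy)-2-ethenylphenoxy]-1,4-bis(4-methoxyphenyl)but-2-yne | COc1ccc([C@H](Oc2cc(OCc3ccccc3)cc(OCc3ccccc3)c2C=C)C#C[C@@H](Oc2cc(OC)cc(OCc3ccccc3)c2C=C)c2ccc(OC)cc2)cc1 | intermediate (key-step precursor)
14 | (2S,2''S)-5,5'',7-tris(benzyloxy)-7''-methoxy-2,2''-bis(4-methoxyphenyl)-2H,2''H-3,3''-bichromene | COc1ccc([C@@H]2Oc3cc(OCc4ccccc4)cc(OCc4ccccc4)c3C=C2C2=Cc3c(OCc4ccccc4)cc(OC)cc3O[C@H]2c2ccc(OC)cc2)cc1 | intermediate (key-step product)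
15 | (2R,2''R)-5,5'',7-tris(benzyloxy)-4,4''-diboranyl-7''-methoxy-2,2''-bis(4-methoxyphenyl)-3,3''-bichromane, with H at C3/C3'' and boron at C4/C4'' on the ring face opposite the 2-aryl group (same arrangement in space as 16) | COc1ccc([C@@H]2Oc3cc(OCc4ccccc4)cc(OCc4ccccc4)c3[C@@H](B)[C@@H]2[C@H]2[C@H](B)c3c(OCc4ccccc4)cc(OC)cc3O[C@H]2c2ccc(OC)cc2)cc1 | intermediate (not isolated)
16 | (2R,3S,4S,2''R,3''S,4''S)-5,5'',7-tris(benzyloxy)-7''-methoxy-2,2''-bis(4-methoxyphenyl)-3,3''-bichromane-4,4''-diol (2,3-cis and 3,4-trans in each ring) | COc1ccc([C@@H]2Oc3cc(OCc4ccccc4)cc(OCc4ccccc4)c3[C@@H](O)[C@@H]2[C@H]2[C@H](O)c3c(OCc4ccccc4)cc(OC)cc3O[C@H]2c2ccc(OC)cc2)cc1 | intermediate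
17 | (2R,3R,2''R,3''R)-5,5'',7-tris(benzyloxy)-7''-methoxy-2,2''-bis(4-methoxyphenyl)-3,3''-bichromane-4,4''-dione | COc1ccc([C@@H]2Oc3cc(OCc4ccccc4)cc(OCc4ccccc4)c3C(=O)[C@@H]2[C@H]2C(=O)c3c(OCc4ccccc4)cc(OC)cc3O[C@H]2c2ccc(OC)cc2)cc1 | intermediate
18 | (2R,3R,2''R,3''R)-5,5'',7-trihydroxy-7''-methoxy-2,2''-bis(4-methoxyphenyl)-3,3''-bichromane-4,4''-dione | COc1ccc([C@@H]2Oc3cc(O)cc(O)c3C(=O)[C@@H]2[C@H]2C(=O)c3c(O)cc(OC)cc3O[C@H]2c2ccc(OC)cc2)cc1 | target

## Step count and risks

Total: 13 steps. Longest linear sequence: 10 steps (steps 4 to 13, from 5).

**Step 10 (key step).** The cascade may stall after the first ring closure. Possible causes are chelation of the styrene-derived carbene by an ortho ether oxygen, slow addition to the crowded alkyne, or capture of the fully substituted vinylcarbene by ethene before it reaches the second, doubly ortho-substituted styrene. Acid- or light-induced ring opening of the 2-aryl-2H-chromenes during isolation would erode C2.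
- Fallback, from 13 back to 14: the alkyne is first treated with the same catalyst under ethene (1 atm, toluene, 80 °C). The small methylidene carbene performs enyne cross-metathesis and gives (1S,4S)-1-[3-(benzyloxy)-2-ethenyl-5-methoxyphenoxy]-4-[3,5-bis(benzyloxy)-2-ethenylphenoxy]-1,4-bis(4-methoxyphenyl)-2,3-dimethylidenebutane F1. F1 is then closed twice by ring-closing metathesis of each diene terminus with its neighbouring styrene, using the phosphine-free second-generation Hoveyda–Grubbs catalyst RuCl2(H2IMes)(=CH-C6H4-2-OiPr) in toluene at 80 °C, to give 14.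

**Step 5 (first Mitsunobu etherification; step 8 repeats it on 11 and shares the hazard).** Partial loss of configuration through ionisation of the alkoxyphosphonium intermediate to a 4-methoxybenzylic, propargylic cation, with SN1-type substitution or C-alkylation of the phenol. Because the two centres are set independently, erosion should appear as a separable diastereomer of 12 and not as lower enantiopurity of 18.
- Fallback, from 5 back to 10: ethynylmagnesium bromide adds to 5 to give racemic 1-(4-methoxyphenyl)prop-2-yn-1-ol F2, which is acetylated to 1-(4-methoxyphenyl)prop-2-yn-1-yl acetate F3. Copper-catalysed enantioselective propargylic substitution with phenol 2 ((CuOTf)2·C6H6, a monovalent copper salt, with a Ph-pybox ligand, iPr2NEt, MeOH, −10 °C) proceeds through a copper allenylidene and converts both enantiomers of F3 into 2,4-bis(benzyloxy)-6-{[(1R)-1-(4-methoxyphenyl)prop-2-yn-1-yl]oxy}benzaldehyde F4, the ligand antipode being chosen for this sense. Wittig methylenation as in step 6 then gives 10.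

**Step 7 (second alkynylation).** Slow turnover or incomplete catalyst control with the bulky, ether-rich alkynylzinc species, giving C1 epimers that are hard to separate because the stereocentres are remote.
- Fallback, from 10 back to 11: deprotonation of 10 at the alkyne terminus (n-BuLi, THF, −78 °C) and acylation with N-methoxy-N-methyl-4-methoxybenzamide gives (4S)-4-[3,5-bis(benzyloxy)-2-ethenylphenoxy]-1,4-bis(4-methoxyphenyl)but-2-yn-1-one F5. Oxazaborolidine-catalysed (Corey–Bakshi–Shibata) reduction with catecholborane in toluene at −78 °C, with the catalyst antipode chosen for the R carbinol, gives 11.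

**Step 11 (double hydroboration).** Boron may be delivered partly to C3 or C3'', leading to β-alkoxyborane elimination and ring opening. The second addition may be delivered intramolecularly from the first borane to the wrong face, or may not go to completion in the crowded diene.
- Fallback, from 14 back to 17: homogeneous hydrogenation with [Ir(cod)(PCy3)(py)]PF6 (H2, CH2Cl2), anti to the 2-aryl groups and sparing the benzyl ethers, gives (2R,3R,2''R,3''R)-5,5'',7-tris(benzyloxy)-7''-methoxy-2,2''-bis(4-methoxyphenyl)-3,3''-bichromane F6. Benzylic oxidation at C4 and C4'' with DDQ in CH2Cl2/H2O, directed there by the dioxygenated A rings, gives the 4,4''-diol as a mixture of C4 epimers F7. Dess–Martin oxidation as in step 12 then gives 17.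

**Step 13 (hydrogenolysis).** Cleavage of the C2–O1 benzylic bonds, which the 4-methoxyphenyl groups activate, or epimerisation at C3 on the catalyst surface.
- Fallback, from 17 to 18: Lewis-acid debenzylation with BCl3 and pentamethylbenzene as cation scavenger in CH2Cl2 at −78 °C, which removes aryl benzyl ethers without hydrogen and leaves unchelated aryl methyl ethers intact. No new compound is made.

## Further compounds

F1 | step 10 | (1S,4S)-1-[3-(benzyloxy)-2-ethenyl-5-methoxyphenoxy]-4-[3,5-bis(benzyloxy)-2-ethenylphenoxy]-1,4-bis(4-methoxyphenyl)-2,3-dimethylidenebutane | COc1ccc([C@H](Oc2cc(OCc3ccccc3)cc(OCc3ccccc3)c2C=C)C(=C)C(=C)[C@@H](Oc2cc(OC)cc(OCc3ccccc3)c2C=C)c2ccc(OC)cc2)cc1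
F2 | step 5 | rac-1-(4-methoxyphenyl)prop-2-yn-1-ol | COc1ccc(C(O)C#C)cc1
F3 | step 5 | rac-1-(4-methoxyphenyl)prop-2-yn-1-yl acetate | COc1ccc(C(OC(C)=O)C#C)cc1
F4 | step 5 | 2,4-bis(benzyloxy)-6-{[(1R)-1-(4-methoxyphenyl)prop-2-yn-1-yl]oxy}benzaldehyde | COc1ccc([C@H](Oc2cc(OCc3ccccc3)cc(OCc3ccccc3)c2C=O)C#C)cc1
F5 | step 7 | (4S)-4-[3,5-bis(benzyloxy)-2-ethenylphenoxy]-1,4-bis(4-methoxyphenyl)but-2-yn-1-one | COc1ccc([C@H](Oc2cc(OCc3ccccc3)cc(OCc3ccccc3)c2C=C)C#CC(=O)c2ccc(OC)cc2)cc1
F6 | step 11 | (2R,3R,2''R,3''R)-5,5'',7-tris(benzyloxy)-7''-methoxy-2,2''-bis(4-methoxyphenyl)-3,3''-bichromane | COc1ccc([C@@H]2Oc3cc(OCc4ccccc4)cc(OCc4ccccc4)c3C[C@@H]2[C@H]2Cc3c(OCc4ccccc4)cc(OC)cc3O[C@H]2c2ccc(OC)cc2)cc1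
F7 | step 11 | (2R,3S,2''R,3''S)-5,5'',7-tris(benzyloxy)-7''-methoxy-2,2''-bis(4-methoxyphenyl)-3,3''-bichromane-4,4''-diol, mixture of C4 and C4'' epimers | COc1ccc([C@@H]2Oc3cc(OCc4ccccc4)cc(OCc4ccccc4)c3C(O)[C@@H]2[C@H]2C(O)c3c(OCc4ccccc4)cc(OC)cc3O[C@H]2c2ccc(OC)cc2)cc1
F0 | step 13 | none | none
A1 | alternative 1 | threo-butane-2,3-diyl bis[(E)-3-(4-hydroxyphenyl)prop-2-enoate] (single enantiomer; tether stereocentres left unspecified in the SMILES) | CC(OC(=O)/C=C/c1ccc(O)cc1)C(C)OC(=O)/C=C/c1ccc(O)cc1
A2 | alternative 1 | all-R 2,6-bis(4-hydroxyphenyl)-3,7-dioxabicyclo[3.3.0]octane-4,8-dione | Oc1ccc([C@@H]2OC(=O)[C@@H]3[C@H]2C(=O)O[C@H]3c2ccc(O)cc2)cc1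
A3 | alternative 2 | 5-(benzyloxy)-3-{2-[2,4-bis(benzyloxy)-6-(4-methoxybenzyloxy)phenyl]-1-diazo-2-oxoethyl}-7-methoxy-2-(4-methoxyphenyl)-4H-chromen-4-one | COc1ccc(COc2cc(OCc3ccccc3)cc(OCc3ccccc3)c2C(=O)C(=[N+]=[N-])c2c(-c3ccc(OC)cc3)oc3cc(OC)cc(OCc4ccccc4)c3c2=O)cc1
A4 | alternative 2 | (2R,3R)-cis-3-(flavon-3-yl)flavanone, tri-O-benzyl | COc1ccc([C@@H]2Oc3cc(OCc4ccccc4)cc(OCc4ccccc4)c3C(=O)[C@@H]2c2c(-c3ccc(OC)cc3)oc3cc(OC)cc(OCc4ccccc4)c3c2=O)cc1
A5 | alternative 3 | 2,5-bis(4-methoxyphenyl)furan | COc1ccc(-c2ccc(-c3ccc(OC)cc3)o2)cc1
A6 | alternative 3 | 3,5-bis(benzyloxy)-2-(hydroxymethyl)phenol | OCc1c(O)cc(OCc2ccccc2)cc1OCc1ccccc1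
A7 | alternative 3 | 3,5-bis(benzyloxy)-6-methylidenecyclohexa-2,4-dien-1-one | C=C1C(=O)C=C(OCc2ccccc2)C=C1OCc1ccccc1
A8 | alternative 3 | furan-bridged bis-ketal of the cis,cis-3,3''-biflavan, tetra-O-benzyl | COc1ccc([C@@]23Oc4cc(OCc5ccccc5)cc(OCc5ccccc5)c4C[C@@H]2[C@H]2Cc4c(OCc5ccccc5)cc(OCc5ccccc5)cc4O[C@@]2(c2ccc(OC)cc2)O3)cc1
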